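Amounts come first: larch and maple each hold twice as much substrate as reagent, so the reagent is the limiting reagent and the two products together can reach 50.0% of the substrates charged.

- larch: left-handed substrate 0.10 M; reagent 0.100 M; free catalyst 10 mM; right-handed substrate 0.10 M; temperature 40 °C; time 15 h
- maple: left-handed substrate 0.10 M; reagent 0.100 M; free catalyst 10 mM; right-handed substrate 0.10 M; temperature 50 °C; time 15 h

    free catalyst + left-handed substrate ⇌ catalyst intermediate A (K1 = 48 M⁻¹, k1 = 3400 M⁻¹ h⁻¹, Ea1 = 38.0 kJ mol⁻¹, ΔH1 = −47.0 kJ mol⁻¹)
    free catalyst + right-handed substrate ⇌ catalyst intermediate B (K2 = 4.1 M⁻¹, k2 = 4200 M⁻¹ h⁻¹, Ea2 = 54.0 kJ mol⁻¹, ΔH2 = −23.0 kJ mol⁻¹)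
    reagent + catalyst intermediate A → free catalyst + left-handed product (k3 = 17 M⁻¹ h⁻¹, Ea3 = 50.0 kJ mol⁻¹)
    reagent + catalyst intermediate B → free catalyst + right-handed product (k4 = 7.0 M⁻¹ h⁻¹, Ea4 = 65.0 kJ mol⁻¹)
    left-handed substrate ⇌ right-handed substrate (k5 = 0.93 h⁻¹, Ea5 = 99.0 kJ mol⁻¹)
    reagent ⇌ dormant form (K6 = 0.76, k6 = 0.32 h⁻¹, Ea6 = 92.0 kJ mol⁻¹, ΔH6 = −32.0 kJ mol⁻¹)
    free catalyst → spent catalyst (k7 = 4.0 × 10⁻⁴ h⁻¹, Ea7 = 128 kJ mol⁻¹)
    (constants at 40 °C)

1. which of the two there is more of at the end, larch (right-handed product / left-handed product)
2. which of the two there is more of at the end, maple (right-handed product / left-handed product)
3. amount of left-handed product at the end, in percent of the left-handed substrate and right-handed substrate together charged, larch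
4. amount of left-handed product at the end, in percent of the left-handed substrate and right-handed substrate together charged, maple

- free catalyst is single-handed; left-handed substrate and right-handed substrate are mirror images of each other, charged as a racemate, each of them at the stated concentration
- constants are those at 40 °C; use the activation energies and enthalpies for any other temperature

The reckoning here stays with larch. It follows one reagent molecule through its forks and asks which given numbers change its chances. Catalyst intermediate A falls back at 70.8 h⁻¹ and meets reagent at 1.70 h⁻¹ at full charge, so it goes forward with a chance of 2.34%. Catalyst intermediate B falls back faster still. In larch binding therefore stands close to equilibrium, and the equilibrium constants count for more than the binding rate constants. In larch racemisation relaxes with a half-life of 0.373 h, and reagent and dormant form relax with 0.935 h. The two substrates in larch are thus reckoned as nearly equal, and of the dormant-form constants the equilibrium constant is the one used. A catalyst molecule kept free for the whole of the run has a chance of 0.600% of becoming spent catalyst, and that step makes no difference to larch.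

 The selectivity factor, the reagent step constant times the binding constant on the left-handed route over the same product on the right-handed route, is 28.4. A consumed reagent molecule thus gives left-handed product with a chance of 96.6%, and larch ends richer in left-handed product. With that factor divided by 2, the chance is still 93.4%. In larch catalyst intermediate A, the resting state, is reckoned to hold 77.3% of the catalyst at the charged substrate fractions, and its binding constant divided by 2 gives 63.0%. At equilibrium with the dormant form, the reagent in larch is free for 56.8% of the time.

The reagent step constant, that share, the catalyst charge, the free fraction and the time multiply to 1.12. This is the reagent exposure, the mean number of productive meetings offered to one reagent molecule, reagent loss being taken as pseudo-first-order. The reckoned fraction of reagent used in larch is 67.4%. With the reagent step constant divided by 2 it is 42.9%, lower than the 59.9% reckoned with the left-handed binding constant divided by 2, so the reagent step constant has to be known better. The product of the ceiling, the fraction used and the left-handed chance gives larch 32.5% of left-handed product.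

The forecast gives left-handed product for larch and left-handed product for maple, at 32.7% and 40.6%, slightly above this reckoning for larch, holding that “the catalyst sits mostly as intermediate A”.

Larch ends at 32.1% of left-handed product with 1.19% of right-handed product, and maple at 40.2% with 2.30%. At the end of larch, 18% of the reagent stands free, and the dormant form holds 15.8% of the reagent charge. A neighbour of larch charged with 0.025 M of free catalyst is reckoned at an exposure of 2.80, which gives 45.4% of left-handed product. That neighbour ends at 43.5%.

Its constants are made up; the run is a simulation.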